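Blue is charged with 4.25 times the initiator of ochre, on the same 0.050 M of free monomer. Which ends with the longer chains?

all flasks: free monomer 0.050 M
- dusk: initiator 0.065 mM; run made earlier
- midnight: initiator 0.28 mM; run made earlier
- blue: initiator 0.34 mM; time 3.0 d
- ochre: initiator 0.080 mM; time 3.0 d

| dusk: time / h | dusk: monomer in chains / % | midnight: time / h | midnight: monomer in chains / % |
|---|---|---|---|
| 4.00 | 0.5 | 4.00 | 1.1 |
| 6.00 | 2.3 | 6.00 | 2.2 |
| 12.0 | 1.0 | 12.0 | 7.3 |
| 20.0 | 3.5 | 20.0 | 12.5 |
| 30.0 | 5.8 | 30.0 | 20.9 |
| 48.0 | 8.5 | 48.0 | 32.3 |

(each reading ± 0.5 percentage points)

- the average divides the monomer in chains by the number of chains begun, living and dead together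
- what may be going on: free monomer + living end -> monomer in chains + living end; monomer in chains + living end -> free monomer + living end; free monomer + initiator -> living end + monomer in chains
- the earlier runs do not show the number of chains; that part of a forecast is a guess

* which of the two ends with the longer chains by the average number of monomer units in a chain (chains begun, living or dead) ("neither" if they lie within 10%) (blue / ochre / neither)
* average number of monomer units in a chain (chains begun, living or dead) at the end, blue
* average number of monomer units in a chain (chains begun, living or dead) at the end, ochre

Watch the living end. By the main step alone, free monomer is used at a rate proportional to it, so a steady number of living ends gives a pseudo-first-order fall. Between 12.0 h and 48.0 h, the logarithm of free monomer in midnight falls with a slope of 0.00873 h⁻¹. In dusk the slope is 0.00219 h⁻¹. As readings, the slopes stand at 3.99 to one and the charges at 4.31 to one, so you may let the rate follow the initiator charge.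

Divide the midnight slope by its initiator charge to get a reading of 31.2 M⁻¹ h⁻¹. Call it the growth constant, the fractional loss of free monomer per hour per unit of initiator charged, each taken as one living end.

Now build the flask up. Take the main step with one living end per initiator charged, present from the start. Your reckoning then puts 53.4% in chains for blue and 16.4% for ochre. Divide by the initiator charge, a guess at the number of chains, and the lengths are 78.5 and 103.

Add the start-up. Midnight's straight line reaches zero at 3.32 h, far shorter than 3.0 d. Shift the clock by that, and the lengths fall to 76.1 and 98.4.

Add the return of monomer from chains. Midnight shows no clear slowdown up to 32.3%, so you cannot size it. Your reckoning stays with ochre longer.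

The forecast says ochre, with 72 for blue and 96 for ochre, slightly below your numbers. It assumes that “by 3 d all the initiator has begun chains (assumed, not measured)”.

The simulation gives ochre, with 73.5 for blue and 96.0 for ochre. Ochre's lead is a factor of 1.31, outside the 10% margin.

    free monomer + living end → monomer in chains + living end, rate k1*[living end]*[free monomer] (k = 32.0 M⁻¹ h⁻¹)
    monomer in chains + living end → free monomer + living end, rate k2*[living end] as long as [monomer in chains] is above zero (k = 0.0880 h⁻¹)
    free monomer + initiator → living end + monomer in chains (k = 5.90 M⁻¹ h⁻¹)

On the shifted clock, the growth constant put 51.7% in chains for blue, and blue holds 50.0%. Now carry the growth constant to a neighbour of blue charged with 5.8 × 10⁻⁴ M of initiator, with the same time. The reckoning puts 71.1% in chains at a length of 61.3. That neighbour holds 68.3% of monomer in chains, and its chains average 58.9 units.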